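**Strategy.** Ring A is disconnected completely. Its six carbons alternate oxygen (C2', C4', C6') and carbon (C1', C3', C5') substituents, which is what the union of an alkoxy-substituted vinylketene with an alkynyl ether delivers. One thermal operation on a cyclobutenone and ethoxyacetylene forges C1'–C2', C5'–C6' and C2'–C3', closes ring A, and leaves C1' as the only open carbon for the (R)-2-methylbutanoyl group. The precursor is a 3-methoxy-4-methylcyclobut-2-enone whose C2 carries the C8 methylene of the ring B chromanone, protected as its 5,7-dibenzyl ether. It comes from a ketene–ynol ether cycloaddition.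

Key step: step 11

Remark 1: ring B needs its pyranone oxygen para to the C6 methyl and between C4a and C8. A 3,5-dihydroxy-4-methylbenzoic acid would place a carboxyl carbon there, so ring B is entered from phloroglucinol, and C6 and C8 are told apart through the chelated C5 hydroxyl.

Remark 2: a free C7 hydroxyl would trap the ketene carbon as a six-membered lactone, and a free C5 hydroxyl would be acylated by methylketene. Both ring B phenols therefore stay benzylated through the key step.

Remark 3: compounds 1, 2, 12, 16, 19 (as its hexane solution) and 25 are taken as purchased. Compound 18 is used as the racemate at cyclobutenone C4, which becomes the aromatic C3'.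

Step 1
Reactants: 1 phloroglucinol, 2 3-methylbut-2-enoic acid
Product: 3 5,7-dihydroxy-2,2-dimethylchroman-4-one
Conditions: P2O5, MeSO3H, 70 °C
Reagents that add atoms: none
Why: Friedel–Crafts acylation of the threefold-symmetric triol by the activated acid, then acid-promoted oxa-Michael closure of the aryl enone, should give the chromanone with no regiochemical choice to make.

Step 2
Reactants: 3 5,7-dihydroxy-2,2-dimethylchroman-4-one
Product: 4 7-(benzyloxy)-5-hydroxy-2,2-dimethylchroman-4-one
Conditions: BnBr (1.05 equiv), K2CO3, acetone, reflux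
Reagents that add atoms: benzyl bromide, BrCc1ccccc1
Why: Williamson etherification should take only the C7 hydroxyl, because the C5 hydroxyl is held in a hydrogen bond to the C4 carbonyl and is far less nucleophilic.

Step 3
Reactants: 4 7-(benzyloxy)-5-hydroxy-2,2-dimethylchroman-4-one
Product: 5 7-(benzyloxy)-5-hydroxy-6-iodo-2,2-dimethylchroman-4-one
Conditions: BnMe3N·ICl2 (1.05 equiv), CaCO3, CH2Cl2/MeOH, 25 °C
Reagents that add atoms: benzyltrimethylammonium dichloroiodate, C[N+](C)(C)Cc1ccccc1.Cl[I-]Cl
Why: electrophilic aromatic iodination is steered ortho to the free chelated C5 phenol and should therefore mark C6, leaving C8 between the two ether oxygens untouched.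

Step 4
Reactants: 5 7-(benzyloxy)-5-hydroxy-6-iodo-2,2-dimethylchroman-4-one
Product: 6 7-(benzyloxy)-5-hydroxy-2,2,6-trimethylchroman-4-one
Conditions: MeZnCl (3 equiv), PdCl2(dppf) (5 mol%), THF, 50 °C
Reagents that add atoms: methylzinc chloride, C[Zn]Cl
Why: Negishi coupling should replace the C6 iodide by methyl under base-free conditions that cannot open the pyranone ring, the phenol merely consuming one equivalent of the zinc reagent.

Step 5
Reactants: 6 7-(benzyloxy)-5-hydroxy-2,2,6-trimethylchroman-4-one
Product: 7 7-(benzyloxy)-5-hydroxy-2,2,6-trimethyl-4-oxochromane-8-carbaldehyde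
Conditions: POCl3, DMF, 0 → 35 °C; then ice-water
Reagents that add atoms: N,N-dimethylformamide, CN(C)C=O; water, O
Why: Vilsmeier–Haack formylation can only strike C8, the single open ring carbon, which is para to the free C5 hydroxyl and flanked by O1 and the C7 ether, while the mild temperature should spare the enolisable C4 ketone.

Step 6
Reactants: 7 7-(benzyloxy)-5-hydroxy-2,2,6-trimethyl-4-oxochromane-8-carbaldehyde
Product: 8 5,7-bis(benzyloxy)-2,2,6-trimethyl-4-oxochromane-8-carbaldehyde
Conditions: BnBr, K2CO3, n-Bu4NI (cat.), DMF, 45 °C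
Reagents that add atoms: benzyl bromide, BrCc1ccccc1
Why: Williamson etherification in a dipolar solvent should cap the hydrogen-bonded C5 hydroxyl, whose acidity is raised by the new para formyl group.

Step 7
Reactants: 8 5,7-bis(benzyloxy)-2,2,6-trimethyl-4-oxochromane-8-carbaldehyde
Product: 9 5,7-bis(benzyloxy)-8-(hydroxymethyl)-2,2,6-trimethylchroman-4-one
Conditions: NaBH4 (0.5 equiv), THF/MeOH, −10 °C
Reagents that add atoms: none
Why: chemoselective borohydride reduction should take the aldehyde alone, since the C4 ketone is hindered and deactivated by three donor oxygens on its ring.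

Step 8
Reactants: 9 5,7-bis(benzyloxy)-8-(hydroxymethyl)-2,2,6-trimethylchroman-4-one
Product: 11 5,7-bis(benzyloxy)-8-(chloromethyl)-2,2,6-trimethylchroman-4-one, via mesylate 10 (not isolated)
Conditions: MsCl, Et3N, CH2Cl2, 0 → 25 °C
Reagents that add atoms: methanesulfonyl chloride, CS(=O)(=O)Cl
Why: sulfonylation followed by nucleophilic substitution, the electron-rich benzylic mesylate being displaced in the flask by the chloride released from the sulfonyl chloride.

Step 9
Reactants: 11 5,7-bis(benzyloxy)-8-(chloromethyl)-2,2,6-trimethylchroman-4-one, 12 chloroacetaldehyde dimethyl acetal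
Product: 15 5,7-bis(benzyloxy)-8-(3-methoxyprop-2-yn-1-yl)-2,2,6-trimethylchroman-4-one, via lithium methoxyacetylide 13 (not isolated), via (methoxyethynyl)zinc chloride 14 (not isolated)
Conditions: 12, LiNEt2 (3.0 equiv), THF, 0 °C; ZnCl2 (excess), 0 °C; then 11, Pd(PPh3)4 (5 mol%), THF, 25 °C
Reagents that add atoms: none
Why: double elimination of the chloroacetal gives the methoxyacetylide, and after transmetalation a Negishi benzyl–alkynyl coupling through a benzylpalladium chloride should form the ynol ether, the alkynylzinc being inert towards the C4 ketone and the excess ZnCl2 tying up diethylamine and methoxide.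

Step 10
Reactants: 15 5,7-bis(benzyloxy)-8-(3-methoxyprop-2-yn-1-yl)-2,2,6-trimethylchroman-4-one, 16 propanoyl chloride
Product: 18 2-{[5,7-bis(benzyloxy)-2,2,6-trimethyl-4-oxochroman-8-yl]methyl}-3-methoxy-4-methylcyclobut-2-en-1-one (racemic at C4), via methylketene 17 (not isolated)
Conditions: 16 (slow addition), Et3N, CH2Cl2, 25 → 40 °C
Reagents that add atoms: none
Why: ketene–alkyne [2+2] cycloaddition, in which the ketene carbonyl carbon bonds to the nucleophilic alkyne carbon bearing the ring B methylene and the methyl-bearing ketene carbon bonds to the methoxy-bearing carbon, so only the 2-alkyl-3-methoxy-4-methyl isomer should form, with slow addition holding back ketene dimerisation.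

Step 11
Reactants: 18 2-{[5,7-bis(benzyloxy)-2,2,6-trimethyl-4-oxochroman-8-yl]methyl}-3-methoxy-4-methylcyclobut-2-en-1-one, 19 ethoxyacetylene
Product: 24 5,7-bis(benzyloxy)-8-[(2-ethoxy-4-hydroxy-6-methoxy-5-methylphenyl)methyl]-2,2,6-trimethylchroman-4-one, via vinylketene 20 (not isolated), via 4-vinylcyclobutenone 21 (not isolated), via dienylketene 22 (not isolated), via cyclohexadienone 23 (not isolated)
Conditions: 19 (5 equiv), toluene, sealed tube, 85 → 110 °C; then K2CO3, MeOH, 25 °C
Reagents that add atoms: none
Why: Thermal four-electron conrotatory opening of 18, with the C4 methyl turning outward, gives 3-methoxyvinylketene 20, whose ketene C=C adds the alkyne in a [2+2] cycloaddition to give 21; this second cyclobutenone opens to dienylketene 22, which closes to 23 and tautomerises to phenol 24. The sequence is a Danheiser benzannulation, here with a 3-alkoxycyclobutenone as the less usual vinylketene source. Ring A closes by a disrotatory six-electron electrocyclisation of 22 that joins the ketene carbon (C2') to the methyl-bearing terminus (C3'); the opening of 21 is reversible, so only the isomer with ketene and vinyl cis is drained forward. No stereocentre is formed, the racemic C4 of 18 becoming the aromatic C3'. The step needs one regiochemistry in the [2+2] event, and the polarisation of ethoxyacetylene secures it: its nucleophilic unsubstituted carbon bonds to the ketene carbonyl carbon (C1'–C2') and its oxygen-bearing carbon to the other ketene carbon (C6'–C5'), so that OH and OEt flank the open C1' and the methoxy group lands on C4'. The benzylated ring B offers no hydroxyl to trap either ketene, ethoxyacetylene is used in excess because it slowly fragments by a retro-ene reaction at the upper temperature, and the basic methanol treatment returns any phenol that was acylated by a ketene.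

Step 12
Reactants: 24 5,7-bis(benzyloxy)-8-[(2-ethoxy-4-hydroxy-6-methoxy-5-methylphenyl)methyl]-2,2,6-trimethylchroman-4-one, 25 (R)-2-methylbutanoic acid
Product: 27 5,7-bis(benzyloxy)-8-({2-ethoxy-4-hydroxy-6-methoxy-5-methyl-3-[(2R)-2-methylbutanoyl]phenyl}methyl)-2,2,6-trimethylchroman-4-one, via (R)-2-methylbutanoyl chloride 26 (not isolated)
Conditions: 25, (COCl)2, DMF (cat.), CH2Cl2, 0 → 25 °C; then 24, TiCl4 (1.2 equiv), CH2Cl2, −40 → 0 °C
Reagents that add atoms: none
Why: Friedel–Crafts acylation directed by the titanium phenoxide of the C2' hydroxyl should acylate C1', the only open and most electron-rich carbon, and the R centre is carried over from 25 unchanged because the acid chloride is made and used without base, so that no ketene can form.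

Step 13
Reactants: 27 5,7-bis(benzyloxy)-8-({2-ethoxy-4-hydroxy-6-methoxy-5-methyl-3-[(2R)-2-methylbutanoyl]phenyl}methyl)-2,2,6-trimethylchroman-4-one
Product: 28 5,7-dihydroxy-8-({2,4-dihydroxy-6-methoxy-5-methyl-3-[(2R)-2-methylbutanoyl]phenyl}methyl)-2,2,6-trimethylchroman-4-one
Conditions: BCl3 (8 equiv), C6HMe5, CH2Cl2, −78 → 25 °C; MeOH quench
Reagents that add atoms: none
Why: Lewis acid ether cleavage, in which BCl3 removes both benzyl groups (the cations being captured by pentamethylbenzene) and, through chelation to the C1' ketone, the ortho ethyl ether, while the C4' methyl ether, para to the ketone and unable to chelate, should survive and the stereocentre is not touched.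

**Compound list**

1 | phloroglucinol (benzene-1,3,5-triol) | Oc1cc(O)cc(O)c1 | starting material
2 | 3-methylbut-2-enoic acid | CC(C)=CC(=O)O | starting material
3 | 5,7-dihydroxy-2,2-dimethylchroman-4-one | CC1(C)CC(=O)c2c(O)cc(O)cc2O1 | intermediate
4 | 7-(benzyloxy)-5-hydroxy-2,2-dimethylchroman-4-one | CC1(C)CC(=O)c2c(O)cc(OCc3ccccc3)cc2O1 | intermediate
5 | 7-(benzyloxy)-5-hydroxy-6-iodo-2,2-dimethylchroman-4-one | CC1(C)CC(=O)c2c(O)c(I)c(OCc3ccccc3)cc2O1 | intermediate
6 | 7-(benzyloxy)-5-hydroxy-2,2,6-trimethylchroman-4-one | CC1(C)CC(=O)c2c(O)c(C)c(OCc3ccccc3)cc2O1 | intermediate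
7 | 7-(benzyloxy)-5-hydroxy-2,2,6-trimethyl-4-oxochromane-8-carbaldehyde | CC1(C)CC(=O)c2c(O)c(C)c(OCc3ccccc3)c(C=O)c2O1 | intermediate
8 | 5,7-bis(benzyloxy)-2,2,6-trimethyl-4-oxochromane-8-carbaldehyde | CC1(C)CC(=O)c2c(OCc3ccccc3)c(C)c(OCc3ccccc3)c(C=O)c2O1 | intermediate
9 | 5,7-bis(benzyloxy)-8-(hydroxymethyl)-2,2,6-trimethylchroman-4-one | CC1(C)CC(=O)c2c(OCc3ccccc3)c(C)c(OCc3ccccc3)c(CO)c2O1 | intermediate
10 | [5,7-bis(benzyloxy)-2,2,6-trimethyl-4-oxochroman-8-yl]methyl methanesulfonate | CC1(C)CC(=O)c2c(OCc3ccccc3)c(C)c(OCc3ccccc3)c(COS(C)(=O)=O)c2O1 | intermediate (not isolated)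
11 | 5,7-bis(benzyloxy)-8-(chloromethyl)-2,2,6-trimethylchroman-4-one | CC1(C)CC(=O)c2c(OCc3ccccc3)c(C)c(OCc3ccccc3)c(CCl)c2O1 | intermediate
12 | chloroacetaldehyde dimethyl acetal (2-chloro-1,1-dimethoxyethane) | COC(CCl)OC | starting material
13 | lithium methoxyacetylide | [Li]C#COC | intermediate (not isolated)
14 | (methoxyethynyl)zinc chloride | Cl[Zn]C#COC | intermediate (not isolated)
15 | 5,7-bis(benzyloxy)-8-(3-methoxyprop-2-yn-1-yl)-2,2,6-trimethylchroman-4-one | COC#CCc1c(OCc2ccccc2)c(C)c(OCc2ccccc2)c2c1OC(C)(C)CC2=O | intermediate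
16 | propanoyl chloride | CCC(=O)Cl | starting material
17 | methylketene (prop-1-en-1-one) | CC=C=O | intermediate (not isolated)
18 | 2-{[5,7-bis(benzyloxy)-2,2,6-trimethyl-4-oxochroman-8-yl]methyl}-3-methoxy-4-methylcyclobut-2-en-1-one (racemic at C4) | COC1=C(Cc2c(OCc3ccccc3)c(C)c(OCc3ccccc3)c3c2OC(C)(C)CC3=O)C(=O)C1C | intermediate
19 | ethoxyacetylene (ethoxyethyne) | CCOC#C | starting material
20 | vinylketene: 2-(ring B methyl)-3-methoxypenta-1,3-dien-1-one, ketene carbon and methyl trans | O=C=C(Cc1c(OCc2ccccc2)c(C)c(OCc2ccccc2)c2c1OC(C)(C)CC2=O)/C(OC)=C/C | intermediate (not isolated)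
21 | 4-vinylcyclobutenone: 3-ethoxy-4-(ring B methyl)-4-(1-methoxyprop-1-enyl)cyclobut-2-en-1-one (racemic) | O=C1C=C(OCC)C1(Cc1c(OCc2ccccc2)c(C)c(OCc2ccccc2)c2c1OC(C)(C)CC2=O)/C(OC)=C/C | intermediate (not isolated)
22 | dienylketene: 3-ethoxy-4-(ring B methyl)-5-methoxyhepta-1,3,5-trien-1-one, ketenyl and methoxypropenyl cis | O=C=C/C(OCC)=C(Cc1c(OCc2ccccc2)c(C)c(OCc2ccccc2)c2c1OC(C)(C)CC2=O)\C(OC)=C\C | intermediate (not isolated)
23 | cyclohexadienone: 3-ethoxy-4-(ring B methyl)-5-methoxy-6-methylcyclohexa-2,4-dien-1-one (racemic) | O=C1C=C(OCC)C(Cc2c(OCc3ccccc3)c(C)c(OCc3ccccc3)c3c2OC(C)(C)CC3=O)=C(OC)C1C | intermediate (not isolated)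
24 | 5,7-bis(benzyloxy)-8-[(2-ethoxy-4-hydroxy-6-methoxy-5-methylphenyl)methyl]-2,2,6-trimethylchroman-4-one | CCOc1cc(O)c(C)c(OC)c1Cc1c(OCc2ccccc2)c(C)c(OCc2ccccc2)c2c1OC(C)(C)CC2=O | intermediate
25 | (R)-2-methylbutanoic acid | CC[C@@H](C)C(=O)O | starting material
26 | (R)-2-methylbutanoyl chloride | CC[C@@H](C)C(=O)Cl | intermediate (not isolated)
27 | 5,7-bis(benzyloxy)-8-({2-ethoxy-4-hydroxy-6-methoxy-5-methyl-3-[(2R)-2-methylbutanoyl]phenyl}methyl)-2,2,6-trimethylchroman-4-one | CC[C@@H](C)C(=O)c1c(O)c(C)c(OC)c(Cc2c(OCc3ccccc3)c(C)c(OCc3ccccc3)c3c2OC(C)(C)CC3=O)c1OCC | intermediate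
28 | 5,7-dihydroxy-8-({2,4-dihydroxy-6-methoxy-5-methyl-3-[(2R)-2-methylbutanoyl]phenyl}methyl)-2,2,6-trimethylchroman-4-one | CC[C@@H](C)C(=O)c1c(O)c(C)c(OC)c(Cc2c(O)c(C)c(O)c3c2OC(C)(C)CC3=O)c1O | target

**Step count.** Total: 13 steps. Longest linear sequence: 13 steps (1 → 28).

**Steps most likely to fail**

Step 11. The vinylogous-ester character of 18 may make the first electrocyclic opening so slow that, at the temperature it needs, ethoxyacetylene is lost by retro-ene fragmentation and the cyclobutenone decomposes before the cascade starts. The fallback makes the same vinylketene at room temperature by 1,4-dehydrochlorination instead of ring opening. It sets out from 11: alkylation of ethyl 3-oxopentanoate (K2CO3, NaI, acetone) should give ethyl 2-{[5,7-bis(benzyloxy)-2,2,6-trimethyl-4-oxochroman-8-yl]methyl}-3-oxopentanoate F1. O-methylation of its enolate (KHMDS, MeOTf, THF/DMPU, −78 °C) should give the 3-methoxypent-2-enoate F2, hydrolysis (LiOH, THF/water) the acid F3, and oxalyl chloride the acid chloride F4. Treating F4 with Et3N in the presence of 19 at 25 °C, then warming to 80 °C, should remove the γ-hydrogen to form 20, which runs through 21, 22 and 23 and comes back to the route at 24.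

Step 9. Diethylamine and methoxide released with the acetylide may substitute the reactive benzylic chloride, or slow transmetalation may let the benzylpalladium species homocouple or be reduced. The fallback replaces the basic zinc acetylide made in the flask by an isolated, amine-free tin acetylide used under neutral conditions. From 12 (LiNEt2, then Bu3SnCl, distillation), tributyl(methoxyethynyl)stannane F5 is prepared, and a Stille coupling with 11 (Pd(PPh3)4, toluene, 60 °C) should give the ynol ether. The fallback sets out from 11 and comes back at 15.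

Step 13. Cleavage of the ethyl ether next to a ketone that is already chelated by the C2' oxygen may be slow. Long exposure to BCl3 could then remove the C4' methyl ether, open the pyranone ring so that it recloses on O5 (Wessely–Moser-type scrambling), or erode the α-stereocentre through enolisation. The fallback changes the group on the C6' oxygen to methyl, which is cleaved much faster and at lower temperature. It sets out from 18: methoxyacetylene F6 (from 12 with NaNH2 in liquid NH3, then aqueous NH4Cl, distilled into toluene) is used in the benzannulation to give the C6' methyl ether F7. Acylation as in step 12 should give ketone F8, and BCl3 with C6HMe5 at −78 → 0 °C should remove the two benzyl groups and the ortho methyl ether, coming back to the route at 28.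

**Further compounds**

F1 | step 11 | ethyl 2-{[5,7-bis(benzyloxy)-2,2,6-trimethyl-4-oxochroman-8-yl]methyl}-3-oxopentanoate (racemic) | CCC(=O)C(Cc1c(OCc2ccccc2)c(C)c(OCc2ccccc2)c2c1OC(C)(C)CC2=O)C(=O)OCC
F2 | step 11 | ethyl 2-{[5,7-bis(benzyloxy)-2,2,6-trimethyl-4-oxochroman-8-yl]methyl}-3-methoxypent-2-enoate (alkene geometry not controlled) | CCC(OC)=C(Cc1c(OCc2ccccc2)c(C)c(OCc2ccccc2)c2c1OC(C)(C)CC2=O)C(=O)OCC
F3 | step 11 | 2-{[5,7-bis(benzyloxy)-2,2,6-trimethyl-4-oxochroman-8-yl]methyl}-3-methoxypent-2-enoic acid | CCC(OC)=C(Cc1c(OCc2ccccc2)c(C)c(OCc2ccccc2)c2c1OC(C)(C)CC2=O)C(=O)O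
F4 | step 11 | 2-{[5,7-bis(benzyloxy)-2,2,6-trimethyl-4-oxochroman-8-yl]methyl}-3-methoxypent-2-enoyl chloride | CCC(OC)=C(Cc1c(OCc2ccccc2)c(C)c(OCc2ccccc2)c2c1OC(C)(C)CC2=O)C(=O)Cl
F5 | step 9 | tributyl(methoxyethynyl)stannane | COC#C[Sn](CCCC)(CCCC)CCCC
F6 | step 13 | methoxyacetylene | COC#C
F7 | step 13 | 5,7-bis(benzyloxy)-8-[(4-hydroxy-2,6-dimethoxy-5-methylphenyl)methyl]-2,2,6-trimethylchroman-4-one | COc1cc(O)c(C)c(OC)c1Cc1c(OCc2ccccc2)c(C)c(OCc2ccccc2)c2c1OC(C)(C)CC2=O
F8 | step 13 | 5,7-bis(benzyloxy)-8-({4-hydroxy-2,6-dimethoxy-5-methyl-3-[(2R)-2-methylbutanoyl]phenyl}methyl)-2,2,6-trimethylchroman-4-one | CC[C@@H](C)C(=O)c1c(O)c(C)c(OC)c(Cc2c(OCc3ccccc3)c(C)c(OCc3ccccc3)c3c2OC(C)(C)CC3=O)c1OC
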